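**Plan**

- Cuts: the three phenolic O–H bonds (MOM ethers), the aryl C5′–C11 bond (B-alkyl Suzuki–Miyaura coupling), C9=C11 (ketone methylenation), C2–S (traceless sulfone), C3–C4 (radical ring closure), then C10–C1 and C10–CH3 (two enolate alkylations), back to (R)-carvone.
- Forward: ring B is bought as the carvone ring, C10 is made quaternary, ring A is closed by a hydrogen-atom-transfer-initiated 6-endo radical cyclization, and the arene is joined last at C11.
- Enabling feature: ring B (C5–C10) carries a methyl on the alkene carbon C8 and, 1,4-related to it, C5 holding the gem-dimethyl carbon C4. This is the enone-plus-isopropenyl pattern of carvone, so C4 and one of its methyls are already present and the other methyl arises from the isopropenyl CH2 as the C3–C4 bond closes ring A.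
- Stereochemistry: C5 is the carvone stereocentre. C10 follows from the order of the two alkylations (second electrophile anti to isopropenyl), which leaves only a trans ring fusion open. C9 comes from α-face hydroboration anti to the axial C10 methyl.

Key step: step 3

Remarks on the chemistry: drimane numbering (C1–C11) is used for the terpenoid atoms and primed numbers for the arene; compounds 1–6 use carvone numbering (C1 carbonyl, C5 isopropenyl-bearing carbon, C6 the α′ carbon). Compound 3 is carried as its C6 epimer mixture because that centre is planarised in step 2. Compounds 7 and 8 are carried as C2 epimer mixtures because that centre is removed in step 5, and their SMILES leave C2 undefined. The target has the (5S,9S,10S) configuration.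

**Route**

Step 1
Reactants: 1 (R)-(−)-carvone
Product: 3 6-methylcarvone (C6 epimers; trans epimer expected to predominate), via lithium dienolate of carvone 2 (not isolated)
Conditions: LiN(i-Pr)2 (1.1 equiv), THF, −78 °C; then MeI, −78 → 0 °C
Reagents that add atoms: iodomethane (MeI), CI
Why: LiN(i-Pr)2 removes the kinetically most accessible α′ proton (C6) of the cross-conjugated enone and the lithium dienolate 2 is C-methylated by MeI (classical kinetic enolate alkylation), which should give 3 mainly as the trans epimer, although the new C6 centre is irrelevant because it is planarised again in step 2.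

Step 2
Reactants: 3 6-methylcarvone; 4 2,3-bis(phenylsulfonyl)prop-1-ene
Product: 6 (5S,6S)-2,6-dimethyl-6-[2-(phenylsulfonyl)prop-2-en-1-yl]-5-(prop-1-en-2-yl)cyclohex-2-en-1-one, via lithium enolate of 6-methylcarvone 5 (not isolated)
Conditions: LiN(i-Pr)2, THF, −78 → 0 °C; then enolate added to 4 (1.3 equiv), THF, −78 → −20 °C
Reagents that add atoms: none
Why: Deprotonation of 3 at C6 gives the fully substituted enolate 5, which should add to the CH2 terminus of the vinyl sulfone of 4 and expel benzenesulfinate from the neighbouring carbon (enolate SN2′ addition–elimination alkylation), the electrophile approaching the enolate face anti to the adjacent isopropenyl group so that the quaternary carbon (future C10) is formed with the sulfonylallyl arm trans and the methyl cis to isopropenyl.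

Step 3
Reactants: 6 (5S,6S)-2,6-dimethyl-6-[2-(phenylsulfonyl)prop-2-en-1-yl]-5-(prop-1-en-2-yl)cyclohex-2-en-1-one
Product: 7 (4aS,8aS)-2,5,5,8a-tetramethyl-7-(phenylsulfonyl)-4a,5,6,7,8,8a-hexahydronaphthalen-1(4H)-one (2-phenylsulfonyl-11-nordrim-7-en-9-one; trans-fused; C2 epimers)
Conditions: Fe(acac)3 (30 mol %), PhSiH3 (2.5 equiv), EtOH/(CH2OH)2 5:1, 0.02 M, 60 °C
Reagents that add atoms: none
Why: A hydride of trivalent iron, generated from Fe(acac)3 and PhSiH3, should transfer a hydrogen atom to the CH2 of the isopropenyl group, the only electron-rich alkene of 6, which creates the second C4 methyl and a nucleophilic tertiary radical at C4; this radical adds to the unsubstituted CH2 terminus (C3) of the vinyl sulfone, and the α-sulfonyl radical so formed is reduced by divalent iron and protonated by the alcohol solvent. The closest known reaction type is the metal-hydride hydrogen-atom-transfer reductive olefin coupling, here an intramolecular Giese addition of a 1,1-disubstituted donor alkene to an electron-poor acceptor alkene. Ring A (C1–C2–C3–C4–C5–C10) closes in the 6-endo-trig mode by formation of the C3–C4 bond through a chair transition state with both arms equatorial on ring B. No stereocentre of the target is created: the trans ring fusion (5α-H, 10β-CH3) is dictated by the trans relationship of the two arms fixed in step 2, and the only new centre, the sulfone-bearing C2, is set without control by the final protonation and is deleted in step 5. The step needs 6-endo rather than 5-exo closure and hydrogen-atom transfer to the isopropenyl group alone; the first is secured by the sulfonyl group on the internal acceptor carbon, which blocks that carbon and makes attack at CH2 lead to the stabilised α-sulfonyl radical, and the second by the electron-poor character of the enone and the vinyl sulfone, the enone β-carbon being in addition out of reach of the C4 radical.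

Step 4
Reactants: 7 2-phenylsulfonyl-11-nordrim-7-en-9-one
Product: 8 2-(phenylsulfonyl)drima-7,9(11)-diene (5S,10S; C2 epimers)
Conditions: Cp2TiMe2 (3 equiv), toluene/THF, 75 °C, dark
Reagents that add atoms: dimethyltitanocene (Cp2TiMe2), C[Ti](C)(C1C=CC=C1)C1C=CC=C1
Why: Petasis methylenation: thermolysis of Cp2TiMe2 releases methane and the titanium methylidene Cp2Ti=CH2, which should engage the hindered, conjugated C9 carbonyl in a [2+2] addition and cycloreversion to the exocyclic C9=C11 alkene under non-basic conditions that leave the acidic α-sulfonyl C–H and the two ring-fusion centres untouched.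

Step 5
Reactants: 8 2-(phenylsulfonyl)drima-7,9(11)-diene
Product: 9 (5S,10S)-drima-7,9(11)-diene
Conditions: 6% Na/Hg, Na2HPO4, MeOH/THF, −20 °C → rt
Reagents that add atoms: none
Why: Electron transfer from Na/Hg to the phenyl sulfone cleaves the C2–S bond and the resulting carbanion is protonated in the buffered methanol (classical reductive desulfonylation), which should erase the uncontrolled C2 centre while the unactivated diene and the C5 and C10 centres are not affected.

Step 6
Reactants: 10 methyl 2,3,4-trihydroxybenzoate
Product: 11 methyl 5-bromo-2,3,4-trihydroxybenzoate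
Conditions: NBS (1.0 equiv), MeCN, −10 → 0 °C
Reagents that add atoms: N-bromosuccinimide (NBS), O=C1CCC(=O)N1Br
Why: Electrophilic aromatic substitution by NBS should occur at C5, the only free position that is ortho to one hydroxyl (C4–OH) and para to another (C2–OH), whereas C6 is ortho to the deactivating ester, and one equivalent of reagent at low temperature limits over-bromination and oxidation of the pyrogallol unit.

Step 7
Reactants: 11 methyl 5-bromo-2,3,4-trihydroxybenzoate
Product: 12 methyl 5-bromo-2,3,4-tris(methoxymethoxy)benzoate
Conditions: MOMCl (4.5 equiv), i-Pr2NEt (6 equiv), n-Bu4NI (cat.), CH2Cl2, 0 → 40 °C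
Reagents that add atoms: chloromethyl methyl ether (MOMCl), COCCl
Why: O-Alkylation of the three phenols with MOMCl and a hindered amine base (Williamson-type acetal ether formation) should give ethers that tolerate the basic palladium coupling of step 8 and fall off under mild acid, the excess reagent, iodide catalysis and gentle heating serving to drive the hydrogen-bonded C2 hydroxyl to completion.

Step 8
Reactants: 9 drima-7,9(11)-diene; 12 methyl 5-bromo-2,3,4-tris(methoxymethoxy)benzoate
Product: 14 methyl 5-[(5S,9S,10S)-drim-7-en-11-yl]-2,3,4-tris(methoxymethoxy)benzoate, via B-(drim-7-en-11-yl)-9-BBN 13 (not isolated)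
Conditions: 9-BBN (0.5 M in THF, 1.5 equiv), THF, 65 °C; then 12, Pd(dppf)Cl2 (5 mol %), AsPh3 (10 mol %), Cs2CO3, DMF/H2O, 50 °C
Reagents that add atoms: none
Why: 9-BBN should hydroborate only the exocyclic 1,1-disubstituted C9=C11 alkene, with boron at the terminal C11 and hydrogen delivered to C9 from the α face opposite the axial C10 methyl group, which sets C9 (H α, C11 β and equatorial), and the primary alkylborane 13 then enters a B-alkyl Suzuki–Miyaura coupling with aryl bromide 12 at zerovalent palladium generated from Pd(dppf)Cl2, where the wide-bite-angle diphosphine favours reductive elimination over β-hydride elimination.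

Step 9
Reactants: 14 methyl 5-[(5S,9S,10S)-drim-7-en-11-yl]-2,3,4-tris(methoxymethoxy)benzoate
Product: 15 methyl 5-[(5S,9S,10S)-drim-7-en-11-yl]-2,3,4-trihydroxybenzoate (CNP0185238.1)
Conditions: HCl (1.25 M in MeOH), MeOH/THF, 0 °C → rt
Reagents that add atoms: none
Why: Acid-catalysed acetal exchange with methanol should remove the three MOM groups as dimethoxymethane at or below room temperature, where the methyl ester can only exchange with methanol degenerately and the trisubstituted C7=C8 alkene is not protonated, so that no cyclisation of the C4′ phenol onto C8 and no change at C5, C9 or C10 is expected.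

**Compound list**

1 | (R)-(−)-carvone | CC1=CC[C@H](CC1=O)C(C)=C | starting material
2 | lithium dienolate of carvone (kinetic α′ enolate, C1=C6 and C2=C3) | [Li]OC1=C[C@H](C(C)=C)CC=C1C | intermediate
3 | 6-methylcarvone, C6 epimer mixture; the (5R,6S) trans epimer is drawn | O=C1C(C)=CC[C@@H](C(C)=C)[C@@H]1C | intermediate
4 | 2,3-bis(phenylsulfonyl)prop-1-ene | C=C(CS(=O)(=O)c1ccccc1)S(=O)(=O)c1ccccc1 | starting material
5 | lithium enolate of 6-methylcarvone (tetrasubstituted C1=C6 enolate) | [Li]OC1=C(C)[C@H](C(C)=C)CC=C1C | intermediate
6 | (5S,6S)-2,6-dimethyl-6-[2-(phenylsulfonyl)prop-2-en-1-yl]-5-(prop-1-en-2-yl)cyclohex-2-en-1-one; C6 methyl cis and sulfonylallyl trans to isopropenyl | O=C1C(C)=CC[C@@H](C(C)=C)[C@]1(C)CC(=C)S(=O)(=O)c2ccccc2 | intermediate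
7 | (4aS,8aS)-2,5,5,8a-tetramethyl-7-(phenylsulfonyl)-4a,5,6,7,8,8a-hexahydronaphthalen-1(4H)-one (2-phenylsulfonyl-11-nordrim-7-en-9-one; trans-fused, 5α-H, 10β-CH3; C2 epimers) | O=C1C(C)=CC[C@H]2C(C)(C)CC(S(=O)(=O)c3ccccc3)C[C@]12C | intermediate
8 | 2-(phenylsulfonyl)drima-7,9(11)-diene (5S,10S; exocyclic C9=C11, C7=C8 with C8 methyl; C2 epimers) | C=C1C(C)=CC[C@H]2C(C)(C)CC(S(=O)(=O)c3ccccc3)C[C@]12C | intermediate
9 | (5S,10S)-drima-7,9(11)-diene | C=C1C(C)=CC[C@H]2C(C)(C)CCC[C@]12C | intermediate
10 | methyl 2,3,4-trihydroxybenzoate | COC(=O)c1ccc(O)c(O)c1O | starting material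
11 | methyl 5-bromo-2,3,4-trihydroxybenzoate | COC(=O)c1cc(Br)c(O)c(O)c1O | intermediate
12 | methyl 5-bromo-2,3,4-tris(methoxymethoxy)benzoate | COC(=O)c1cc(Br)c(OCOC)c(OCOC)c1OCOC | intermediate
13 | 9-[(5S,9S,10R)-drim-7-en-11-yl]-9-borabicyclo[3.3.1]nonane (9α-H, C11 β) | B1(C2CCCC1CCC2)C[C@H]3C(C)=CC[C@H]4C(C)(C)CCC[C@]34C | intermediate
14 | methyl 5-[(5S,9S,10S)-drim-7-en-11-yl]-2,3,4-tris(methoxymethoxy)benzoate | COC(=O)c1cc(C[C@H]2C(C)=CC[C@H]3C(C)(C)CCC[C@]23C)c(OCOC)c(OCOC)c1OCOC | intermediate
15 | methyl 5-[(5S,9S,10S)-drim-7-en-11-yl]-2,3,4-trihydroxybenzoate, that is methyl 2,3,4-trihydroxy-5-{[(1S,4aS,8aS)-2,5,5,8a-tetramethyl-1,4,4a,5,6,7,8,8a-octahydronaphthalen-1-yl]methyl}benzoate (CNP0185238.1) | COC(=O)c1cc(C[C@H]2C(C)=CC[C@H]3C(C)(C)CCC[C@]23C)c(O)c(O)c1O | target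

**Counts**

Total step count: 9 (steps 1–9). Longest linear sequence: 7 steps (steps 1, 2, 3, 4, 5, 8 and 9, from carvone 1 to target 15). The arene branch (steps 6 and 7) joins at step 8.

**Steps most likely to fail, with fallbacks**

Step 3 (radical ring closure). Hydrogen-atom transfer may not stay confined to the isopropenyl group, with the vinyl sulfone or the enone being reduced instead. Alternatively the tertiary C4 radical may be quenched before it cyclises, so that plain hydrogenation of the isopropenyl group wins. The fallback generates the same C4 radical from a carbon–bromine bond. It sets out from 6: Markovnikov hydrobromination of the isopropenyl group with HBr in AcOH at 0 °C, as carvone itself behaves, should give the tertiary bromide 5-(2-bromopropan-2-yl)-2,6-dimethyl-6-[2-(phenylsulfonyl)prop-2-en-1-yl]cyclohex-2-en-1-one F1 with the ring configuration of 6. Slow addition of Bu3SnH and AIBN to F1 in benzene at 80 °C should then bring about the same 6-endo closure onto the vinyl sulfone (tin-hydride radical cyclization), and the route is rejoined at 7.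

Step 2 (quaternary carbon by SN2′ alkylation). The hindered enolate may be quenched by proton transfer from the acidic allylic CH2 of 4. A second conjugate addition of enolate to the vinyl sulfone of the product, or incomplete facial selectivity at the new quaternary carbon, are the other ways it may go wrong. The fallback introduces the three-carbon arm as a 2-bromoallyl group and installs the sulfone afterwards. It sets out from 3: enolate 5 (LiN(i-Pr)2, THF, −78 °C) is alkylated with 2,3-dibromopropene, a plain SN2 allylation with the same anti approach, to give (5S,6S)-6-(2-bromoprop-2-en-1-yl)-2,6-dimethyl-5-(prop-1-en-2-yl)cyclohex-2-en-1-one F2. Copper-catalysed coupling of the vinyl bromide of F2 with PhSO2Na (CuI, N,N′-dimethylethylenediamine, DMSO, 100 °C) should then give the vinyl sulfone, and the route is rejoined at 6.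

Step 8 (hydroboration and B-alkyl coupling in one pot). Facial selectivity in the hydroboration may be incomplete, and this cannot be corrected because borane 13 is not purified. Transmetalation of the β-branched alkylborane beside the quaternary C10 may also be slow, so that protodeboronation or β-hydride elimination overtakes the coupling. The fallback secures C9 at an isolable alcohol and forms the C11–aryl bond from two electrophiles. It sets out from 9: borane 13 is formed as before and oxidised (NaOH, H2O2, 0 °C) to drimenol F3, from which any C9 epimer can be removed by chromatography. Appel iodination (I2, PPh3, imidazole, CH2Cl2) should give 11-iododrim-7-ene F4. Nickel-catalysed reductive cross-electrophile coupling of F4 with aryl bromide 12 (NiBr2(dme), 4,4′-di-tert-butyl-2,2′-bipyridine, Zn, N,N-dimethylacetamide, 60 °C) should then deliver the coupled product, and the route is rejoined at 14.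

**Further compounds**

F1 | step 3 | 5-(2-bromopropan-2-yl)-2,6-dimethyl-6-[2-(phenylsulfonyl)prop-2-en-1-yl]cyclohex-2-en-1-one (ring configuration of 6) | O=C1C(C)=CC[C@@H](C(C)(C)Br)[C@]1(C)CC(=C)S(=O)(=O)c2ccccc2
F2 | step 2 | (5S,6S)-6-(2-bromoprop-2-en-1-yl)-2,6-dimethyl-5-(prop-1-en-2-yl)cyclohex-2-en-1-one | O=C1C(C)=CC[C@@H](C(C)=C)[C@]1(C)CC(Br)=C
F3 | step 8 | drimenol, (5S,9S,10S)-drim-7-en-11-ol | OC[C@H]1C(C)=CC[C@H]2C(C)(C)CCC[C@]12C
F4 | step 8 | (5S,9S,10S)-11-iododrim-7-ene | IC[C@H]1C(C)=CC[C@H]2C(C)(C)CCC[C@]12C
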